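**Plan**

- Target: (2S)-5,7-dimethoxy-2-(4-methoxyphenyl)-6-prenylchromane (flavan numbering O1, C2, C3, C4, C4a, C5–C8, C8a; ring A = benzo ring, ring B = 4-methoxyphenyl, ring C = pyran ring).
- Enabling feature: in ring C the C3–C4 unit lies between C4a of ring A and the O1-bound stereocentre C2, so at the alkene level it is a C3=C4 bond that a vinyl group on C4a and a vinyl group on C2 can form by metathesis. The only other alkene, the trisubstituted prenyl alkene on C6, is meta to C4a and should stay out.
- Retrosynthetic cuts, in order: C3–C4 saturation (chromane to 2H-chromene); C3=C4 (ring-closing metathesis); O1–C2 (allylic etherification of a 2-vinylphenol with 4-methoxycinnamyl methyl carbonate); then on ring A the vinyl group (from CHO), the C4–C4a bond (formylation), the C8a–O bond (from C–H through C–B) and the C6–prenyl bond, back to 1,3-dimethoxybenzene.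
- Forward: ring A is dressed first (prenyl, OH, CHO, vinyl), ring B arrives together with C2 through the O1–C2 bond, ring C closes last and is then saturated.
- Stereochemistry: C2, the only stereocentre, is set in the iridium-catalysed allylic etherification by a chiral phosphoramidite ligand and is carried unchanged through metathesis and diimide reduction.

Key step: step 8

Assumption: for aryloxide attack on a cinnamyl carbonate the (Sa,Sc,Sc) enantiomer of the binaphthol/bis(1-phenylethyl)amine phosphoramidite is taken to give the (S) ether, by analogy with the usual sense of this catalyst class with heteroatom nucleophiles; if the first run shows the opposite sense, the mirror-image ligand is used and nothing else changes.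

**Route**

Step 1
Reactants: 1 1,3-dimethoxybenzene; 2 1-bromo-3-methylbut-2-ene (prenyl bromide)
Product: 4 1,3-dimethoxy-2-(3-methylbut-2-en-1-yl)benzene, via 2,6-dimethoxyphenyllithium 3 (not isolated)
Conditions: n-BuLi (1.1 equiv), THF, 0 °C to rt; then CuBr·SMe2 (10 mol%), 2, −20 °C to rt
Reagents that add atoms: none
Why: Directed ortho-lithiation places lithium at C2 between the two methoxy groups, and copper-catalysed SN2 allylation of the aryllithium with the primary bromide should give the linear prenyl arene and not the 1,1-dimethylallyl isomer.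

Step 2
Reactants: 4 1,3-dimethoxy-2-(3-methylbut-2-en-1-yl)benzene
Product: 5 2-[3,5-dimethoxy-4-(3-methylbut-2-en-1-yl)phenyl]-4,4,5,5-tetramethyl-1,3,2-dioxaborolane
Conditions: B2pin2 (1.0 equiv), [Ir(OMe)(cod)]2 (1.5 mol%), 4,4'-di-tert-butyl-2,2'-bipyridine (3 mol%), hexane, 50 °C
Reagents that add atoms: bis(pinacolato)diboron, CC1(C)OB(OC1(C)C)B1OC(C)(C)C(C)(C)O1
Why: Iridium-catalysed aromatic C–H borylation is sterically controlled and C5 is the only ring C–H without an ortho substituent, while the hindered trisubstituted alkene is expected to be a poor partner for the iridium boryl species under these mild conditions.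

Step 3
Reactants: 5 2-[3,5-dimethoxy-4-(3-methylbut-2-en-1-yl)phenyl]-4,4,5,5-tetramethyl-1,3,2-dioxaborolane
Product: 6 3,5-dimethoxy-4-(3-methylbut-2-en-1-yl)phenol
Conditions: 30% aq. H2O2, NaOH, THF, 0 °C to rt; then aq. Na2S2O3, pH 6
Reagents that add atoms: hydrogen peroxide, OO
Why: Oxidation of an arylboronate with basic hydrogen peroxide proceeds by 1,2-shift of the aryl group from boron to oxygen and hydrolysis, and the nucleophilic hydroperoxide does not epoxidise an isolated electron-rich alkene.

Step 4
Reactants: 6 3,5-dimethoxy-4-(3-methylbut-2-en-1-yl)phenol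
Product: 7 6-hydroxy-2,4-dimethoxy-3-(3-methylbut-2-en-1-yl)benzaldehyde
Conditions: MgCl2 (2 equiv), Et3N (4 equiv), (CH2O)n (6 equiv), MeCN, reflux; then 1 M HCl
Reagents that add atoms: paraformaldehyde (formaldehyde), C=O
Why: In the magnesium-mediated ortho-formylation (Casnati–Skattebøl reaction) the magnesium phenoxide delivers formaldehyde only ortho to oxygen, the two ortho positions of 6 are equivalent, and a second formaldehyde oxidises the benzylic alkoxide to the aldehyde.

Step 5
Reactants: 7 6-hydroxy-2,4-dimethoxy-3-(3-methylbut-2-en-1-yl)benzaldehyde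
Product: 8 2-ethenyl-3,5-dimethoxy-4-(3-methylbut-2-en-1-yl)phenol
Conditions: Ph3PCH3Br (2.5 equiv), KOtBu (2.5 equiv), THF, 0 °C to rt; then aq. NH4Cl; product kept cold and used promptly
Reagents that add atoms: methyltriphenylphosphonium bromide, C[P+](c1ccccc1)(c1ccccc1)c1ccccc1.[Br-]
Why: Wittig methylenation with excess ylide, which first deprotonates the phenol and then olefinates the phenoxide aldehyde, as is usual for salicylaldehydes.

Step 6
Reactants: 9 (E)-4-methoxycinnamyl alcohol [(2E)-3-(4-methoxyphenyl)prop-2-en-1-ol]
Product: 10 (2E)-3-(4-methoxyphenyl)prop-2-en-1-yl methyl carbonate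
Conditions: ClCO2Me (1.3 equiv), pyridine, CH2Cl2, 0 °C
Reagents that add atoms: methyl chloroformate, COC(Cl)=O
Why: Acylation of a primary allylic alcohol with a chloroformate under mild base gives the carbonate leaving group needed for ionisation on iridium without touching the E alkene.

Step 7
Reactants: 8 2-ethenyl-3,5-dimethoxy-4-(3-methylbut-2-en-1-yl)phenol; 10 (2E)-3-(4-methoxyphenyl)prop-2-en-1-yl methyl carbonate
Product: 12 2-ethenyl-3,5-dimethoxy-1-{[(1S)-1-(4-methoxyphenyl)prop-2-en-1-yl]oxy}-4-(3-methylbut-2-en-1-yl)benzene, via lithium 2-ethenyl-3,5-dimethoxy-4-(3-methylbut-2-en-1-yl)phenolate 11 (not isolated)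
Conditions: 8, LiN(SiMe3)2 (1.0 equiv), THF, 0 °C; then 10 (1.3 equiv), [Ir(cod)Cl]2 (2 mol%), (Sa,Sc,Sc)-O,O'-(1,1'-binaphthalene-2,2'-diyl) N,N-bis(1-phenylethyl)phosphoramidite (4 mol%, pre-activated with n-PrNH2, volatiles removed), THF, rt; neutral work-up
Reagents that add atoms: none
Why: In this iridium-catalysed asymmetric allylic etherification the carbonate ionises to a (π-allyl)iridium complex carrying the cyclometalated phosphoramidite, the aryloxide attacks the aryl-substituted allyl terminus on the face away from the metal to give the branched ether, and the ligand-fixed allyl face sets C2 as S.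

Step 8
Reactants: 12 2-ethenyl-3,5-dimethoxy-1-{[(1S)-1-(4-methoxyphenyl)prop-2-en-1-yl]oxy}-4-(3-methylbut-2-en-1-yl)benzene
Product: 13 (2S)-5,7-dimethoxy-2-(4-methoxyphenyl)-6-(3-methylbut-2-en-1-yl)-2H-chromene
Conditions: second-generation Grubbs catalyst RuCl2(PCy3)(H2IMes)(=CHPh) (3 mol%), CH2Cl2 (0.01 M), 35 °C, argon sparge, dark; then ethyl vinyl ether, filtration through Et3N-washed silica; used at once
Reagents that add atoms: none
Why: The ruthenium benzylidene exchanges onto the unhindered vinyl group on C2, the new alkylidene adds to the C4a vinyl group in a [2+2] step, and cycloreversion of the ruthenacyclobutane forms the C3=C4 bond and a ruthenium methylidene that carries the chain while ethylene leaves. The closest known reaction type is ring-closing olefin metathesis of 2-vinylaryl allyl ethers to 2H-chromenes. Ring C closes as a six-membered ring through the C3–C4 bond, the new alkene being necessarily cis inside the ring. No stereocentre is formed, and C2 is not a reacting atom, so it keeps the S configuration set in step 7. The selectivity needed is among three alkenes: the two monosubstituted vinyl groups are held close by the ortho ether link and react fast, whereas the prenyl alkene is trisubstituted and meta to the C4a vinyl group, so it can neither close a ring nor cross-metathesise at a comparable rate under dilution with ethylene removal. Neutral, dark conditions and a base-washed filtration are chosen because the C2–O bond of the product is allylic and benzylic and the 2H-chromene can open electrocyclically.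

Step 9
Reactants: 13 (2S)-5,7-dimethoxy-2-(4-methoxyphenyl)-6-(3-methylbut-2-en-1-yl)-2H-chromene
Product: 14 (2S)-5,7-dimethoxy-2-(4-methoxyphenyl)-6-(3-methylbut-2-en-1-yl)-3,4-dihydro-2H-chromene
Conditions: 2-O2NC6H4SO2NHNH2 (4 equiv), Et3N (8 equiv), CH2Cl2, rt, dark
Reagents that add atoms: none
Why: Diimide reduction transfers two hydrogens in a concerted syn step much faster to the cis-disubstituted ring alkene than to the trisubstituted prenyl alkene, and the basic, metal-free medium leaves the benzylic C2–O bond and the C2 configuration alone.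

**Compound list**

1 | 1,3-dimethoxybenzene | COc1cccc(OC)c1 | starting material
2 | 1-bromo-3-methylbut-2-ene (prenyl bromide) | CC(C)=CCBr | starting material
3 | 2,6-dimethoxyphenyllithium | [Li]c1c(OC)cccc1OC | intermediate
4 | 1,3-dimethoxy-2-(3-methylbut-2-en-1-yl)benzene | COc1cccc(OC)c1CC=C(C)C | intermediate
5 | 2-[3,5-dimethoxy-4-(3-methylbut-2-en-1-yl)phenyl]-4,4,5,5-tetramethyl-1,3,2-dioxaborolane | COc1cc(B2OC(C)(C)C(C)(C)O2)cc(OC)c1CC=C(C)C | intermediate
6 | 3,5-dimethoxy-4-(3-methylbut-2-en-1-yl)phenol | COc1cc(O)cc(OC)c1CC=C(C)C | intermediate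
7 | 6-hydroxy-2,4-dimethoxy-3-(3-methylbut-2-en-1-yl)benzaldehyde | COc1cc(O)c(C=O)c(OC)c1CC=C(C)C | intermediate
8 | 2-ethenyl-3,5-dimethoxy-4-(3-methylbut-2-en-1-yl)phenol | COc1cc(O)c(C=C)c(OC)c1CC=C(C)C | intermediate
9 | (E)-4-methoxycinnamyl alcohol | COc1ccc(/C=C/CO)cc1 | starting material
10 | (2E)-3-(4-methoxyphenyl)prop-2-en-1-yl methyl carbonate | COC(=O)OC/C=C/c1ccc(OC)cc1 | intermediate
11 | lithium 2-ethenyl-3,5-dimethoxy-4-(3-methylbut-2-en-1-yl)phenolate | [Li+].[O-]c1cc(OC)c(CC=C(C)C)c(OC)c1C=C | intermediate
12 | 2-ethenyl-3,5-dimethoxy-1-{[(1S)-1-(4-methoxyphenyl)prop-2-en-1-yl]oxy}-4-(3-methylbut-2-en-1-yl)benzene | COc1ccc([C@@H](Oc2cc(OC)c(CC=C(C)C)c(OC)c2C=C)C=C)cc1 | intermediate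
13 | (2S)-5,7-dimethoxy-2-(4-methoxyphenyl)-6-(3-methylbut-2-en-1-yl)-2H-chromene | COc1ccc([C@@H]2C=Cc3c(cc(OC)c(CC=C(C)C)c3OC)O2)cc1 | intermediate
14 | (2S)-5,7-dimethoxy-2-(4-methoxyphenyl)-6-(3-methylbut-2-en-1-yl)-3,4-dihydro-2H-chromene | COc1ccc([C@@H]2CCc3c(cc(OC)c(CC=C(C)C)c3OC)O2)cc1 | target

**Step count**

Total steps: 9. Longest linear sequence: 8 steps (steps 1 to 5 and 7 to 9); step 6 is a one-step side branch.

**Steps most likely to fail**

1. Step 7. The 4-methoxyphenyl group makes both the allyl complex and the product ether easy to ionise. This would erode the enantiomeric purity and drain the branched ether into the linear isomer, and carbon attack by the very electron-rich ring could compete with oxygen attack. The fallback carries ring B as its 4-bromo analogue, whose allyl system ionises far less readily, and introduces the methoxy group last. It sets out from phenol 8 (as its lithium salt 11). Purchased (E)-4-bromocinnamyl alcohol is converted with ClCO2Me and pyridine into (2E)-3-(4-bromophenyl)prop-2-en-1-yl methyl carbonate F1. The same iridium-catalysed etherification with 11 should give 1-{[(1S)-1-(4-bromophenyl)prop-2-en-1-yl]oxy}-2-ethenyl-3,5-dimethoxy-4-(3-methylbut-2-en-1-yl)benzene F2. Ring-closing metathesis as in step 8 should give (2S)-2-(4-bromophenyl)-5,7-dimethoxy-6-(3-methylbut-2-en-1-yl)-2H-chromene F3, and diimide reduction as in step 9 should give (2S)-2-(4-bromophenyl)-5,7-dimethoxy-6-(3-methylbut-2-en-1-yl)-3,4-dihydro-2H-chromene F4. Palladium-catalysed C–O coupling of the aryl bromide with methanol (Pd2(dba)3, tBuBrettPhos, Cs2CO3, MeOH, toluene, 60 °C) then comes back to the route at target 14.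

2. Step 2. The prenyl alkene may be drawn into the reaction, by hydroboration with the pinacolborane formed or by double-bond migration on iridium hydrides, faster than the aromatic C–H bond is borylated. The fallback installs the oxygen before the alkene and sets out from 1. Borylation of 1 under the step 2 conditions, now with no alkene present, should give 2-(3,5-dimethoxyphenyl)-4,4,5,5-tetramethyl-1,3,2-dioxaborolane F5, and H2O2/NaOH oxidation gives 3,5-dimethoxyphenol F6 (which can also simply be purchased). Silylation (iPr3SiCl, imidazole, DMF) gives (3,5-dimethoxyphenoxy)tri(propan-2-yl)silane F7. n-BuLi in THF at 0 °C should lithiate between the two methoxy groups, the bulky and weakly coordinating silyl ether shielding its own ortho positions, to give {2,6-dimethoxy-4-[tri(propan-2-yl)silyloxy]phenyl}lithium F8. CuBr·SMe2-catalysed alkylation with 2 gives [3,5-dimethoxy-4-(3-methylbut-2-en-1-yl)phenoxy]tri(propan-2-yl)silane F9, and Bu4NF in THF comes back to the route at phenol 6.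

3. Step 9. Chemoselectivity may be lost if a large excess of diimide is needed, with partial saturation of the prenyl alkene, and a slow reduction leaves time for electrocyclic opening and racemisation of 13. The fallback replaces diimide transfer by homogeneous catalytic hydrogenation and sets out from 13: H2 (1 atm), RhCl(PPh3)3 (5 mol%), benzene/EtOH, rt. This catalyst hydrogenates cis-disubstituted alkenes far faster than trisubstituted ones and does not hydrogenolyse the benzylic C2–O bond. It comes back to the route directly at 14, and no new compound is made (F0).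

**Further compounds**

F1 | step 7 | (2E)-3-(4-bromophenyl)prop-2-en-1-yl methyl carbonate | COC(=O)OC/C=C/c1ccc(Br)cc1
F2 | step 7 | 1-{[(1S)-1-(4-bromophenyl)prop-2-en-1-yl]oxy}-2-ethenyl-3,5-dimethoxy-4-(3-methylbut-2-en-1-yl)benzene | Brc1ccc([C@@H](Oc2cc(OC)c(CC=C(C)C)c(OC)c2C=C)C=C)cc1
F3 | step 7 | (2S)-2-(4-bromophenyl)-5,7-dimethoxy-6-(3-methylbut-2-en-1-yl)-2H-chromene | Brc1ccc([C@@H]2C=Cc3c(cc(OC)c(CC=C(C)C)c3OC)O2)cc1
F4 | step 7 | (2S)-2-(4-bromophenyl)-5,7-dimethoxy-6-(3-methylbut-2-en-1-yl)-3,4-dihydro-2H-chromene | Brc1ccc([C@@H]2CCc3c(cc(OC)c(CC=C(C)C)c3OC)O2)cc1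
F5 | step 2 | 2-(3,5-dimethoxyphenyl)-4,4,5,5-tetramethyl-1,3,2-dioxaborolane | COc1cc(OC)cc(B2OC(C)(C)C(C)(C)O2)c1
F6 | step 2 | 3,5-dimethoxyphenol | COc1cc(O)cc(OC)c1
F7 | step 2 | (3,5-dimethoxyphenoxy)tri(propan-2-yl)silane | COc1cc(O[Si](C(C)C)(C(C)C)C(C)C)cc(OC)c1
F8 | step 2 | {2,6-dimethoxy-4-[tri(propan-2-yl)silyloxy]phenyl}lithium | [Li]c1c(OC)cc(O[Si](C(C)C)(C(C)C)C(C)C)cc1OC
F9 | step 2 | [3,5-dimethoxy-4-(3-methylbut-2-en-1-yl)phenoxy]tri(propan-2-yl)silane | COc1cc(O[Si](C(C)C)(C(C)C)C(C)C)cc(OC)c1CC=C(C)C
F0 | step 9 | none | none
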